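The C40 chain is cut at C11=C12 and C11'=C12' (C15 + C10 + C15 Wittig), and both end groups come from one building block, because ring B (4'-ketone) is ring A (4-hydroxyl) oxidised. Ring A carries the C4 oxygen, the C5 methyl and the C6 chain all-trans, all equatorial, beside quaternary C1. The route rests on the C1–C6 disconnection that uses this: a tertiary C1 cation closes on C6 of an allylsilane through a chair, which in one operation forms the ring, sets C6 from the acyclic C4/C5 pair and leaves a C7=C8 vinyl handle. The precursor is an open-chain syn 4-acetoxy-5-methyl allylsilane with a tertiary alcohol at C1.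

Key step: step 5

Remark: carotenoid numbering is used for ring and chain atoms; (+)-Ipc2BOMe denotes the reagent made from (−)-α-pinene, whose (Z)-crotyl derivative is expected to add to the Re face of an unbranched aldehyde.
Remark: the γ-hydroxy aldehyde is not used as its lactol, which would open too slowly at −78 °C, the temperature at which the crotylborane keeps its geometry; aldehyde ester 1 is crotylated and the gem-dimethyl carbinol is added afterwards.

Step 1
Reactants: 1 methyl 4-oxobutanoate; 2 cis-but-2-ene
Product: 7 (5S)-5-[(2S)-but-3-en-2-yl]dihydrofuran-2(3H)-one, via (Z)-crotylpotassium 3 (not isolated), via (Z)-crotylbis(isopinocampheyl)borane 4 (not isolated), via borinate ester 5 (not isolated), via hydroxy ester 6 (not isolated)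
Conditions: 2, KOt-Bu, n-BuLi, THF, −78 → −45 °C; (+)-Ipc2BOMe, −78 °C; BF3·OEt2; 1, −78 °C; NaBO3·4H2O, THF/H2O, rt; TsOH·H2O (cat.), CH2Cl2, rt
Reagents that add atoms: none
Why: Brown asymmetric crotylboration, in which the (Z)-crotylborane 4 adds through a closed six-membered chair transition state, the Z geometry giving the syn C4/C5 pair and the isopinocampheyl groups of the (−)-α-pinene series directing attack to the Re face so that both centres should be S, after which perborate cleaves borinate 5 and acid closes hydroxy ester 6 to the γ-lactone.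

Step 2
Reactants: 7 (5S)-5-[(2S)-but-3-en-2-yl]dihydrofuran-2(3H)-one
Product: 8 (5S,6S)-2,6-dimethyloct-7-ene-2,5-diol
Conditions: MeMgBr (3.5 equiv), THF, 0 °C → rt; aq. NH4Cl
Reagents that add atoms: methylmagnesium bromide, C[Mg]Br
Why: Double Grignard addition to a lactone, the first methyl opening the ring to a methyl ketone and the second giving the gem-dimethyl carbinol, so that C1 with both methyl groups and the free C4 hydroxyl arise together without touching either stereocentre.

Step 3
Reactants: 8 (5S,6S)-2,6-dimethyloct-7-ene-2,5-diol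
Product: 9 (3S,4S)-7-hydroxy-3,7-dimethyloct-1-en-4-yl acetate
Conditions: Ac2O (1.2 equiv), pyridine, DMAP (cat.), CH2Cl2, 0 °C
Reagents that add atoms: acetic anhydride, CC(=O)OC(C)=O
Why: Chemoselective acylation, the secondary C4 hydroxyl reacting far faster than the hindered tertiary C1 hydroxyl, which stays free as the later leaving group while the ester makes the C4 oxygen a poor nucleophile.

Step 4
Reactants: 9 (3S,4S)-7-hydroxy-3,7-dimethyloct-1-en-4-yl acetate; 10 allyltrimethylsilane
Product: 11 (2E,4S,5S)-8-hydroxy-4,8-dimethyl-1-(trimethylsilyl)non-2-en-5-yl acetate (E isomer named; the minor 2Z isomer is carried along)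
Conditions: 10 (4 equiv), second-generation Grubbs catalyst (5 mol %), CH2Cl2, 40 °C
Reagents that add atoms: none
Why: Olefin cross-metathesis of two monosubstituted alkenes with loss of ethylene, excess allylsilane suppressing dimerisation of 9, and the alkene geometry being of no concern because both isomers should give the same vinyl product in step 5.

Step 5
Reactants: 11 (2E,4S,5S)-8-hydroxy-4,8-dimethyl-1-(trimethylsilyl)non-2-en-5-yl acetate
Product: 12 (1S,2S,3S)-3-ethenyl-2,4,4-trimethylcyclohexyl acetate
Conditions: SnCl4 (1.1 equiv), CH2Cl2 (0.01 M), −78 → −40 °C; aq. NaHCO3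
Reagents that add atoms: none
Why: SnCl4 binds the tertiary hydroxyl and ionises the C1–O bond, the tertiary cation is attacked by the γ-carbon (C6) of the allylsilane, and the C7 cation, stabilised by the β-silicon, loses the silyl group to leave the C7=C8 vinyl group. The closest known reaction is the Lewis-acid tert-alkylation of allylsilanes (Hosomi–Sakurai type), run here intramolecularly as an allylsilane-terminated cation–olefin cyclisation. The six-membered ring closes 6-exo-trig, C1 bonding to the near alkene carbon while the C6=C7 bond stays outside the ring. C6 is set by a chair transition state in which the C4 acetate and C5 methyl (syn in the chain, hence both equatorial) and the C7 alkenyl arm are all equatorial, so the chain should end trans to the methyl group, all-trans overall. The step needs carbon–carbon closure to beat capture of the cation by the C4 oxygen, proton loss from the cation and protodesilylation; the acyl group makes that oxygen non-nucleophilic, and high dilution, low temperature and an aprotic Lewis acid disfavour the proton-driven paths. Attack through C6 (not C7 or C8) is fixed by the β-silyl effect, and both alkene isomers of 11 converge on 12.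

Step 6
Reactants: 12 (1S,2S,3S)-3-ethenyl-2,4,4-trimethylcyclohexyl acetate
Product: 14 (1S,2S,3S)-3-formyl-2,4,4-trimethylcyclohexyl acetate, via ozonide 13 (not isolated)
Conditions: O3, CH2Cl2, −78 °C; then PPh3, −78 °C → rt
Reagents that add atoms: ozone, [O-][O+]=O
Why: Ozonolysis with reductive work-up, the only alkene being cleaved through the 1,2,4-trioxolane 13 that PPh3 reduces to the C6 aldehyde, whose α-centre already has the more stable equatorial arrangement and so has no drive to epimerise.

Step 7
Reactants: 14 (1S,2S,3S)-3-formyl-2,4,4-trimethylcyclohexyl acetate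
Product: 15 (1S,2S,3S)-2,4,4-trimethyl-3-[(1E)-3-oxobut-1-en-1-yl]cyclohexyl acetate
Conditions: (EtO)2P(O)CH2C(O)CH3 (1.5 equiv), NaH (1.4 equiv), THF, 0 °C → rt
Reagents that add atoms: diethyl (2-oxopropyl)phosphonate, CCOP(=O)(CC(C)=O)OCC
Why: Horner–Wadsworth–Emmons olefination, the stabilised phosphonate anion adding to the hindered aldehyde and eliminating phosphate to give the E enone (C7=C8), with the acetate inert to this weakly nucleophilic anion.

Step 8
Reactants: 15 (1S,2S,3S)-2,4,4-trimethyl-3-[(1E)-3-oxobut-1-en-1-yl]cyclohexyl acetate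
Product: 16 (1S,2S,3S)-3-[(1E)-3-hydroxy-3-methylpenta-1,4-dien-1-yl]-2,4,4-trimethylcyclohexan-1-ol (both epimers at the side-chain carbinol carbon C9)
Conditions: CH2=CHMgBr (5 equiv), THF, −20 → 0 °C; aq. NH4Cl
Reagents that add atoms: vinylmagnesium bromide, C=C[Mg]Br
Why: Grignard 1,2-addition to the enone carbonyl (as in the preparation of vinyl-ionols) with cleavage of the C4 acetate by the excess reagent, the new C9 centre forming as a mixture that is erased on ionisation in the next step.

Step 9
Reactants: 16 (1S,2S,3S)-3-[(1E)-3-hydroxy-3-methylpenta-1,4-dien-1-yl]-2,4,4-trimethylcyclohexan-1-ol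
Product: 17 [(2E,4E)-5-[(1S,2S,3S)-3-hydroxy-2,6,6-trimethylcyclohexyl]-3-methylpenta-2,4-dien-1-yl]triphenylphosphonium bromide
Conditions: PPh3·HBr, MeOH, 0 °C → rt; crystallise
Reagents that add atoms: triphenylphosphine hydrobromide, [Br-].c1ccc(cc1)[PH+](c1ccccc1)c1ccccc1
Why: SN1 substitution with allylic transposition (the standard C15 Wittig salt formation), HBr ionising the doubly allylic tertiary alcohol to a pentadienyl cation (C7 to C11) that PPh3 traps at the unhindered terminus C11, leaving the secondary C4 hydroxyl untouched and giving mainly the 9E salt, which crystallisation should purify.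

Step 10
Reactants: 16 (1S,2S,3S)-3-[(1E)-3-hydroxy-3-methylpenta-1,4-dien-1-yl]-2,4,4-trimethylcyclohexan-1-ol
Product: 18 (2S,3S)-3-[(1E)-3-hydroxy-3-methylpenta-1,4-dien-1-yl]-2,4,4-trimethylcyclohexan-1-one
Conditions: Dess–Martin periodinane (1.2 equiv), NaHCO3, CH2Cl2, 0 °C → rt
Reagents that add atoms: none
Why: Dess–Martin oxidation of the secondary C4 alcohol to the ketone, the tertiary alcohol being unable to oxidise, bicarbonate protecting the acid-sensitive allylic carbinol, and C5 next to the new carbonyl already holding the thermodynamically preferred trans (equatorial) arrangement.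

Step 11
Reactants: 18 (2S,3S)-3-[(1E)-3-hydroxy-3-methylpenta-1,4-dien-1-yl]-2,4,4-trimethylcyclohexan-1-one
Product: 19 [(2E,4E)-3-methyl-5-[(1S,2S)-2,6,6-trimethyl-3-oxocyclohexyl]penta-2,4-dien-1-yl]triphenylphosphonium bromide
Conditions: PPh3·HBr, CH2Cl2, 0 °C → rt; crystallise
Reagents that add atoms: triphenylphosphine hydrobromide, [Br-].c1ccc(cc1)[PH+](c1ccccc1)c1ccccc1
Why: The same SN1 phosphonium salt formation with allylic transposition as in step 9, run without methanol so that the ring ketone is not ketalised, any acid-induced enolisation at C5 returning the stable trans isomer.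

Step 12
Reactants: 17 [(2E,4E)-5-[(1S,2S,3S)-3-hydroxy-2,6,6-trimethylcyclohexyl]-3-methylpenta-2,4-dien-1-yl]triphenylphosphonium bromide; 20 (2E,4E,6E)-2,7-dimethylocta-2,4,6-trienedial
Product: 21 (2E,4E,6E,8E,10E,12E)-13-[(1S,2S,3S)-3-hydroxy-2,6,6-trimethylcyclohexyl]-2,7,11-trimethyltrideca-2,4,6,8,10,12-hexaenal
Conditions: 20 (3 equiv), 1,2-epoxybutane, EtOH, reflux, slow addition of 17, Ar, dark; then heptane, reflux
Reagents that add atoms: none
Why: Wittig olefination under epoxide (salt-free) conditions, bromide opening the epoxide to an alkoxide that deprotonates the salt, the allylic ylide condensing with one aldehyde of the excess dialdehyde to form C11=C12, and heating equilibrating the hindered 11Z isomer to the all-E aldehyde.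

Step 13
Reactants: 21 (2E,4E,6E,8E,10E,12E)-13-[(1S,2S,3S)-3-hydroxy-2,6,6-trimethylcyclohexyl]-2,7,11-trimethyltrideca-2,4,6,8,10,12-hexaenal; 19 [(2E,4E)-3-methyl-5-[(1S,2S)-2,6,6-trimethyl-3-oxocyclohexyl]penta-2,4-dien-1-yl]triphenylphosphonium bromide
Product: 22 (4S,5S,6S,5'S,6'S)-4-hydroxy-5,6,5',6'-tetrahydro-β,β-caroten-4'-one (CNP0107241.1), all-E
Conditions: 19 (1.3 equiv), 1,2-epoxybutane, EtOH, reflux, Ar, dark; then heptane, reflux; crystallise
Reagents that add atoms: none
Why: Wittig olefination under the same epoxide conditions, the ylide of 19 reacting with the aldehyde of 21 much faster than with its own hindered ring ketone to form C11'=C12', and thermal isomerisation with crystallisation should give the all-E carotenoid with all five stereocentres unchanged.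

Compound list
1 | methyl 4-oxobutanoate | COC(=O)CCC=O | starting material
2 | cis-but-2-ene | C/C=C\C | starting material
3 | (Z)-but-2-en-1-ylpotassium | C/C=C\C[K] | intermediate (not isolated)
4 | [(2Z)-but-2-en-1-yl]bis(isopinocampheyl)borane, isopinocampheyl groups of the (−)-α-pinene series | C/C=C\CB([C@H]1C[C@H]2C[C@@H]([C@@H]1C)C2(C)C)[C@H]1C[C@H]2C[C@@H]([C@@H]1C)C2(C)C | intermediate (not isolated)
5 | methyl (4S,5S)-4-{[bis(isopinocampheyl)boranyl]oxy}-5-methylhept-6-enoate | C=C[C@H](C)[C@H](CCC(=O)OC)OB([C@H]1C[C@H]2C[C@@H]([C@@H]1C)C2(C)C)[C@H]1C[C@H]2C[C@@H]([C@@H]1C)C2(C)C | intermediate (not isolated)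
6 | methyl (4S,5S)-4-hydroxy-5-methylhept-6-enoate | C=C[C@H](C)[C@@H](O)CCC(=O)OC | intermediate (not isolated)
7 | (5S)-5-[(2S)-but-3-en-2-yl]dihydrofuran-2(3H)-one | C=C[C@H](C)[C@@H]1CCC(=O)O1 | intermediate
8 | (5S,6S)-2,6-dimethyloct-7-ene-2,5-diol | C=C[C@H](C)[C@@H](O)CCC(C)(C)O | intermediate
9 | (3S,4S)-7-hydroxy-3,7-dimethyloct-1-en-4-yl acetate | C=C[C@H](C)[C@@H](OC(C)=O)CCC(C)(C)O | intermediate
10 | allyltrimethylsilane | C=CC[Si](C)(C)C | starting material
11 | (2E,4S,5S)-8-hydroxy-4,8-dimethyl-1-(trimethylsilyl)non-2-en-5-yl acetate (with minor 2Z isomer) | C[Si](C)(C)C/C=C/[C@H](C)[C@@H](OC(C)=O)CCC(C)(C)O | intermediate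
12 | (1S,2S,3S)-3-ethenyl-2,4,4-trimethylcyclohexyl acetate | C=C[C@H]1[C@H](C)[C@@H](OC(C)=O)CCC1(C)C | intermediate
13 | (1S,2S,3S)-2,4,4-trimethyl-3-(1,2,4-trioxolan-3-yl)cyclohexyl acetate (ozonide, mixture at the trioxolane carbon) | C1OC(OO1)[C@H]2[C@H](C)[C@@H](OC(C)=O)CCC2(C)C | intermediate (not isolated)
14 | (1S,2S,3S)-3-formyl-2,4,4-trimethylcyclohexyl acetate | O=C[C@H]1[C@H](C)[C@@H](OC(C)=O)CCC1(C)C | intermediate
15 | (1S,2S,3S)-2,4,4-trimethyl-3-[(1E)-3-oxobut-1-en-1-yl]cyclohexyl acetate | CC(=O)/C=C/[C@H]1[C@H](C)[C@@H](OC(C)=O)CCC1(C)C | intermediate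
16 | (1S,2S,3S)-3-[(1E)-3-hydroxy-3-methylpenta-1,4-dien-1-yl]-2,4,4-trimethylcyclohexan-1-ol (C9 epimers) | C=CC(C)(O)/C=C/[C@H]1[C@H](C)[C@@H](O)CCC1(C)C | intermediate
17 | [(2E,4E)-5-[(1S,2S,3S)-3-hydroxy-2,6,6-trimethylcyclohexyl]-3-methylpenta-2,4-dien-1-yl]triphenylphosphonium bromide | CC(/C=C/[C@H]1[C@H](C)[C@@H](O)CCC1(C)C)=C\C[P+](c1ccccc1)(c1ccccc1)c1ccccc1.[Br-] | intermediate
18 | (2S,3S)-3-[(1E)-3-hydroxy-3-methylpenta-1,4-dien-1-yl]-2,4,4-trimethylcyclohexan-1-one (C9 epimers) | C=CC(C)(O)/C=C/[C@H]1[C@H](C)C(=O)CCC1(C)C | intermediate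
19 | [(2E,4E)-3-methyl-5-[(1S,2S)-2,6,6-trimethyl-3-oxocyclohexyl]penta-2,4-dien-1-yl]triphenylphosphonium bromide | CC(/C=C/[C@H]1[C@H](C)C(=O)CCC1(C)C)=C\C[P+](c1ccccc1)(c1ccccc1)c1ccccc1.[Br-] | intermediate
20 | (2E,4E,6E)-2,7-dimethylocta-2,4,6-trienedial | O=C/C(C)=C/C=C/C=C(C)/C=O | starting material
21 | (2E,4E,6E,8E,10E,12E)-13-[(1S,2S,3S)-3-hydroxy-2,6,6-trimethylcyclohexyl]-2,7,11-trimethyltrideca-2,4,6,8,10,12-hexaenal | CC(/C=C/C=C(C)/C=C/[C@H]1[C@H](C)[C@@H](O)CCC1(C)C)=C\C=C\C=C(C)\C=O | intermediate
22 | (4S,5S,6S,5'S,6'S)-4-hydroxy-5,6,5',6'-tetrahydro-β,β-caroten-4'-one, all-E | CC(/C=C/C=C(C)/C=C/[C@H]1[C@H](C)[C@@H](O)CCC1(C)C)=C\C=C\C=C(C)\C=C\C=C(C)\C=C\[C@H]1[C@H](C)C(=O)CCC1(C)C | target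

Total step count: 13.
Longest linear sequence: 11 steps (steps 1–9, 12 and 13; the branch through steps 10 and 11 is equally long).

Steps most likely to fail

1. Step 5. The silyl group may be lost by protonation before the ring closes, the C1 cation may lose a proton, or chair control at C6 may be weak. The fallback makes the same C1–C6 bond through a tertiary radical instead of a cation. It sets out from monoacetate 9. Cross-metathesis with allyl phenyl sulfone (second-generation Grubbs catalyst, CH2Cl2, 40 °C) should give the allyl sulfone F1. Acylation of its tertiary alcohol with methyl chlorooxoacetate (Et3N, DMAP, CH2Cl2) should give the methyl oxalate F2, and one equivalent of CsOH in THF/H2O should hydrolyse only the very electrophilic oxalate methyl ester to the cesium oxalate F3. Under blue light with Ir[dF(CF3)ppy]2(dtbbpy)PF6 in DME/DMF, F3 should lose two molecules of CO2. The tertiary radical should close 6-exo onto the allyl sulfone through a chair and expel the sulfonyl radical (radical allylation). This gives 12, where the route is rejoined, without any acid in the flask.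

2. Step 12. The first-formed aldehyde may react with a second ylide (double olefination), and conversion to the all-E isomer may be incomplete. The fallback moves the differentiation of the two aldehyde groups onto the cheap partner. It sets out from dialdehyde 20, which with one equivalent of 2,2-dimethylpropane-1,3-diol (pyridinium p-toluenesulfonate, toluene, rt) should give the monoacetal F4; dialdehyde and bisacetal are separated and recycled. Wittig reaction of F4 with salt 17 (1,2-epoxybutane, EtOH, reflux) can then only occur once and should give the C25 acetal F5. Mild hydrolysis (aqueous oxalic acid, THF, rt) should release aldehyde 21, where the route is rejoined.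

3. Step 8. Conjugate addition or enolisation of the methyl ketone may compete with carbonyl addition, and cleavage of the ester by the Grignard reagent may be incomplete. The fallback separates the two events and uses an acetylide followed by semihydrogenation. It sets out from enone 15. Methanolysis (K2CO3, MeOH, rt) should give the hydroxy enone F6. The small, weakly basic ethynylmagnesium bromide (3 equiv, THF, 0 °C) should add cleanly 1,2 to give the ethynyl carbinol F7. Semihydrogenation of the alkyne (H2, Pd/CaCO3 poisoned with Pb(OAc)2, quinoline, EtOAc) should give diol 16, where the route is rejoined.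

Further compounds
F1 | step 5 | (2E,4S,5S)-8-hydroxy-4,8-dimethyl-1-(phenylsulfonyl)non-2-en-5-yl acetate | O=S(=O)(C/C=C/[C@H](C)[C@@H](OC(C)=O)CCC(C)(C)O)c1ccccc1
F2 | step 5 | methyl (5S,6S,7E)-5-acetoxy-2,6-dimethyl-9-(phenylsulfonyl)non-7-en-2-yl oxalate | O=S(=O)(C/C=C/[C@H](C)[C@@H](OC(C)=O)CCC(C)(C)OC(=O)C(=O)OC)c1ccccc1
F3 | step 5 | cesium 2-{[(5S,6S,7E)-5-acetoxy-2,6-dimethyl-9-(phenylsulfonyl)non-7-en-2-yl]oxy}-2-oxoacetate | [Cs+].O=S(=O)(C/C=C/[C@H](C)[C@@H](OC(C)=O)CCC(C)(C)OC(=O)C(=O)[O-])c1ccccc1
F4 | step 12 | (2E,4E,6E)-7-(5,5-dimethyl-1,3-dioxan-2-yl)-2-methylocta-2,4,6-trienal | O=C/C(C)=C/C=C/C=C(C)/C1OCC(C)(C)CO1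
F5 | step 12 | (1S,2S,3S)-3-[(1E,3E,5E,7E,9E,11E)-12-(5,5-dimethyl-1,3-dioxan-2-yl)-3,7-dimethyltrideca-1,3,5,7,9,11-hexaen-1-yl]-2,4,4-trimethylcyclohexan-1-ol | CC(/C=C/C=C(C)/C=C/[C@H]1[C@H](C)[C@@H](O)CCC1(C)C)=C\C=C\C=C(C)\C1OCC(C)(C)CO1
F6 | step 8 | (3E)-4-[(1S,2S,3S)-3-hydroxy-2,6,6-trimethylcyclohexyl]but-3-en-2-one | CC(=O)/C=C/[C@H]1[C@H](C)[C@@H](O)CCC1(C)C
F7 | step 8 | (1S,2S,3S)-3-[(1E)-3-hydroxy-3-methylpent-1-en-4-yn-1-yl]-2,4,4-trimethylcyclohexan-1-ol | C#CC(C)(O)/C=C/[C@H]1[C@H](C)[C@@H](O)CCC1(C)C
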